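A closed flask at constant volume keeps its charges as a budget: coupling partner spent on one thing is not there for another.

| setting | zeta | eta | flask |
|---|---|---|---|
| starting material | 0.25 M | 0.25 M | 0.25 M |
| fresh partner | 0.20 M | 0.20 M | 0.200 M |
| coupling partner | 0.50 M | 0.34 M | 0.500 M |
| remark | the very flask that is asked about, followed so far | run made earlier |  |
| time |  |  | 10 d |

| zeta: time / h | zeta: target / % | eta: time / d | eta: target / % |
|---|---|---|---|
| 1.33 | 15.1 | 0.104 | 11.4 |
| 5.00 | 25.8 | 0.500 | 9.0 |
| 15.0 | 19.5 | 2.00 | 2.2 |
| 50.0 | 17.9 | 10.0 | 1.0 |

(scatter of a reading: 1 percentage point)



- the best time, 10 d at the latest, for target
- the amount of target, in percent of the starting material charged, at that time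

Two chemists argue at the board. The first holds that target simply decays: the eta readings at 0.500 d and 2.00 d give a half-life of about 0.738 d, so 10 d holds 13.6 half-lives, and the level stretch in zeta is a pause. The second answers that zeta's readings at 15.0 h and 50.0 h differ by 1.6 percentage points, against a scatter of 1 point, so the loss must need a partner that can run out, and she names starting material.

My own reckoning takes her side. Let fresh partner and starting material each take coupling partner one for one, and count the turnovers of starting material that coupling partner can pay for once fresh partner is served: the cover, ([coupling partner] − [fresh partner]) / [starting material] as charged, 1.20 in zeta and 0.560 in eta. Zeta's surplus of coupling partner is more than its starting material, and eta's is less, so on this count starting material outlasts that surplus in eta, where it can go on attacking target, and in zeta it does not. The cover speaks of where the fall ends, not of when the peak comes.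

The forecast reaches her plateau on its own grounds, “no reason to expect a late rise”, and puts the peak at 0.16 d with 27%.

The flask peaks later than that, at 0.229 d, with 27.5%, close to the forecast's height, and at the longest time allowed it still holds 16.5% of target, so simple decay fails here.

    starting material + coupling partner → open intermediate (k = 1.60 × 10⁻⁴ M⁻¹ s⁻¹)
    coupling partner + fresh partner → second intermediate (k = 0.00740 M⁻¹ s⁻¹)
    open intermediate + second intermediate → target (k = 0.0150 M⁻¹ s⁻¹)
    second intermediate → side product A (k = 5.70 × 10⁻⁵ s⁻¹)
    starting material + target → side product B (k = 2.80 × 10⁻⁴ M⁻¹ s⁻¹)

In this flask, with its cover of 1.20, starting material ended at 0%, fresh partner, the limiting reagent, at 0%, and coupling partner at 25% of its charge. The neighbour charged with 0.42 M of starting material, other charges held, has a cover of 0.714, its surplus being less than its starting material. This is the first chemist's region, as eta was. That neighbour reaches 17.1% at best, and by the longest time allowed its target has fallen to 0.521%.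

(All runs come from a simulation from invented constants; the scatter is artificial.)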